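**Retrosynthetic overview**
- The target is 3,8-dihydroxy-5,6,7,4'-tetramethoxyflavone. The last three steps tell the two ring A phenols apart (benzyl on the free 8-OH, methyl on the chelated 5-OH) and then remove both benzyl groups.
- Key disconnection: the O1–C8a bond of ring C. In ring A, C5 and C8 carry para oxygens on either side of the C6 and C7 methoxy groups, so ring A is the reduced form of a 2,3-dimethoxy-1,4-benzoquinone. Its C8a is β to both the C5 quinone carbonyl and the C4 ketone, and the enol oxygen of the side-chain 1,3-diketone adds there.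
- The acylquinone comes from a 2,3,4,5-tetramethoxyphenyl 1,3-diketone by oxidative demethylation. The diketone comes from aldol addition and oxidation of an α-benzyloxy aryl ketone, itself made from lithiated 1,2,3,4-tetramethoxybenzene and a benzyloxyacetic Weinreb amide.
- Ring order: rings A and B are bought as arenes; ring C is the only ring formed (step 6).

Key step: step 6

Remark on the chemistry: the target has no stereocentre. Compounds 7, 8 and 10 are racemic (7 as a mixture of diastereomers) and their stereocentres disappear along the route. Quinone 9 is carried forward crude, directly after extraction.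

**Route**

Step 1
Reactants: 1 benzyloxyacetyl chloride
Product: 2 2-(benzyloxy)-N-methoxy-N-methylacetamide
Conditions: MeNHOMe·HCl, Et3N (2.2 equiv), CH2Cl2, 0 °C to rt
Reagents that add atoms: N,O-dimethylhydroxylamine hydrochloride, CNOC.Cl
Why: N-acylation of the hydroxylamine by the acid chloride (Weinreb amide formation) should proceed cleanly and leaves the benzyl ether untouched.

Step 2
Reactants: 3 1,2,3,4-tetramethoxybenzene; 2 2-(benzyloxy)-N-methoxy-N-methylacetamide
Product: 5 2-(benzyloxy)-1-(2,3,4,5-tetramethoxyphenyl)ethan-1-one, via (2,3,4,5-tetramethoxyphenyl)lithium 4 (not isolated)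
Conditions: n-BuLi, TMEDA, THF, 0 °C; then 2, −78 °C to 0 °C; 1 M HCl quench
Reagents that add atoms: n-butyllithium, [Li]CCCC (its lithium sits in intermediate 4; none of its atoms remain in 5)
Why: Directed ortho-lithiation at the C–H next to the terminal methoxy group gives aryllithium 4, and its addition to the Weinreb amide stops at the chelated tetrahedral intermediate, so the ketone is released only on work-up (Weinreb ketone synthesis).

Step 3
Reactants: 5 2-(benzyloxy)-1-(2,3,4,5-tetramethoxyphenyl)ethan-1-one; 6 4-methoxybenzaldehyde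
Product: 7 2-(benzyloxy)-3-hydroxy-3-(4-methoxyphenyl)-1-(2,3,4,5-tetramethoxyphenyl)propan-1-one (racemic, mixture of diastereomers)
Conditions: LiN(iPr)2, THF, −78 °C; then 6, −78 °C; AcOH quench at −78 °C
Reagents that add atoms: none
Why: Lithium enolate aldol addition, in which kinetic deprotonation of the only enolisable position (the benzyloxy-bearing CH2) and addition to the non-enolisable aldehyde should give the β-hydroxy ketone; its two stereocentres are set without control because the next step removes one and makes the other labile.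

Step 4
Reactants: 7 2-(benzyloxy)-3-hydroxy-3-(4-methoxyphenyl)-1-(2,3,4,5-tetramethoxyphenyl)propan-1-one
Product: 8 2-(benzyloxy)-1-(4-methoxyphenyl)-3-(2,3,4,5-tetramethoxyphenyl)propane-1,3-dione (racemic)
Conditions: IBX (1.5 equiv), DMSO, rt
Reagents that add atoms: none
Why: Hypervalent iodine oxidation of the benzylic secondary alcohol with IBX is a standard way from aldols to 1,3-diketones and uses no base, so retro-aldol cleavage is not expected.

Step 5
Reactants: 8 2-(benzyloxy)-1-(4-methoxyphenyl)-3-(2,3,4,5-tetramethoxyphenyl)propane-1,3-dione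
Product: 9 2-[2-(benzyloxy)-3-(4-methoxyphenyl)-3-oxopropanoyl]-5,6-dimethoxy-1,4-benzoquinone (racemic)
Conditions: (NH4)2Ce(NO3)6 (2.5 equiv), MeCN/H2O 2:1, 0 °C, 10 min; cold extraction, used crude at once
Reagents that add atoms: water, O
Why: Oxidative demethylation, in which one-electron oxidation of the electron-rich ring, attack of water at the two para-related methoxy-bearing carbons and loss of two methanol should give the para-quinone as known for 2,3,4,5-tetramethoxytoluene, while the carbonyl-deactivated anisoyl ring and the benzyl ether should not react.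

Step 6
Reactants: 9 2-[2-(benzyloxy)-3-(4-methoxyphenyl)-3-oxopropanoyl]-5,6-dimethoxy-1,4-benzoquinone
Product: 11 3-(benzyloxy)-5,8-dihydroxy-6,7-dimethoxy-2-(4-methoxyphenyl)-4H-chromen-4-one, via 8aH-chromene-4,8-dione adduct 10 (not isolated)
Conditions: NaOAc (0.2 equiv), AcOH/CH2Cl2 1:4, 0.01 M, argon, 0 °C to rt; then aq. Na2S2O4 wash
Reagents that add atoms: none
Why: Acetate-catalysed enolisation of the 2-benzyloxy-1,3-diketone places a hydroxyl on the anisoyl carbon, and this oxygen adds to the one unsubstituted quinone carbon (the future C8a), which is β to both the C5 quinone carbonyl and the C4 ketone; protonation gives adduct 10, and a second proton shift from C8a to O8 aromatises ring A. The closest known reaction type is the intramolecular oxa-Michael addition of a hydroxyl group to C3 of a 2-acyl-1,4-benzoquinone, as in the closure of 2-(2-hydroxybenzoyl)quinones to xanthones. Ring C closes 6-endo-trig on the C4a=C8a quinone double bond, and it closes through oxygen because the carbon terminus of the enol could only give a four-membered ring. No stereocentre remains, since the C8a centre of 10 is lost on aromatisation. The step needs attack at C8a and not at the methoxy-bearing quinone carbons, which the tether length and the double activation of the only quinone C–H should secure; it also needs ring closure to outrun redox exchange between the product hydroquinone and unreacted quinone, which high dilution, the acidic medium and the reductive wash are meant to control.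

Step 7
Reactants: 11 3-(benzyloxy)-5,8-dihydroxy-6,7-dimethoxy-2-(4-methoxyphenyl)-4H-chromen-4-one
Product: 12 3,8-bis(benzyloxy)-5-hydroxy-6,7-dimethoxy-2-(4-methoxyphenyl)-4H-chromen-4-one
Conditions: BnBr (1.05 equiv), K2CO3 (1.1 equiv), degassed DMF, argon, rt
Reagents that add atoms: benzyl bromide, BrCc1ccccc1
Why: Williamson etherification with one equivalent of base and halide should alkylate the free, more acidic 8-hydroxyl, because the 5-hydroxyl is held in a hydrogen bond to the C4 carbonyl and reacts far more slowly.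

Step 8
Reactants: 12 3,8-bis(benzyloxy)-5-hydroxy-6,7-dimethoxy-2-(4-methoxyphenyl)-4H-chromen-4-one
Product: 13 3,8-bis(benzyloxy)-5,6,7-trimethoxy-2-(4-methoxyphenyl)-4H-chromen-4-one
Conditions: MeI (excess), K2CO3, DMF, 45 °C, sealed vessel
Reagents that add atoms: iodomethane, CI
Why: Williamson methylation under forcing conditions (excess halide, heat, polar aprotic solvent) should break the chelate and methylate the last free hydroxyl, all other oxygens being already capped.

Step 9
Reactants: 13 3,8-bis(benzyloxy)-5,6,7-trimethoxy-2-(4-methoxyphenyl)-4H-chromen-4-one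
Product: 14 3,8-dihydroxy-5,6,7-trimethoxy-2-(4-methoxyphenyl)-4H-chromen-4-one
Conditions: H2 (1 atm), 10% Pd/C, EtOAc/MeOH, rt
Reagents that add atoms: none
Why: Catalytic hydrogenolysis should cleave the aryl and the enol benzyl ether at atmospheric pressure, while the aryl-conjugated C2=C3 bond of the flavone and the methyl ethers stay intact.

**Compound list**

1 | benzyloxyacetyl chloride | O=C(Cl)COCc1ccccc1 | starting material
2 | 2-(benzyloxy)-N-methoxy-N-methylacetamide | CON(C)C(=O)COCc1ccccc1 | intermediate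
3 | 1,2,3,4-tetramethoxybenzene | COc1ccc(OC)c(OC)c1OC | starting material
4 | (2,3,4,5-tetramethoxyphenyl)lithium | [Li]c1cc(OC)c(OC)c(OC)c1OC | intermediate
5 | 2-(benzyloxy)-1-(2,3,4,5-tetramethoxyphenyl)ethan-1-one | COc1cc(C(=O)COCc2ccccc2)c(OC)c(OC)c1OC | intermediate
6 | 4-methoxybenzaldehyde | COc1ccc(C=O)cc1 | starting material
7 | 2-(benzyloxy)-3-hydroxy-3-(4-methoxyphenyl)-1-(2,3,4,5-tetramethoxyphenyl)propan-1-one (racemic, diastereomer mixture) | COc1ccc(C(O)C(OCc2ccccc2)C(=O)c2cc(OC)c(OC)c(OC)c2OC)cc1 | intermediate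
8 | 2-(benzyloxy)-1-(4-methoxyphenyl)-3-(2,3,4,5-tetramethoxyphenyl)propane-1,3-dione (racemic) | COc1ccc(C(=O)C(OCc2ccccc2)C(=O)c2cc(OC)c(OC)c(OC)c2OC)cc1 | intermediate
9 | 2-[2-(benzyloxy)-3-(4-methoxyphenyl)-3-oxopropanoyl]-5,6-dimethoxy-1,4-benzoquinone (racemic) | COC1=C(OC)C(=O)C(C(=O)C(OCc2ccccc2)C(=O)c2ccc(OC)cc2)=CC1=O | intermediate
10 | 3-(benzyloxy)-5-hydroxy-6,7-dimethoxy-2-(4-methoxyphenyl)-8aH-chromene-4,8-dione (racemic) | COC1=C(OC)C(=O)C2OC(c3ccc(OC)cc3)=C(OCc3ccccc3)C(=O)C2=C1O | intermediate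
11 | 3-(benzyloxy)-5,8-dihydroxy-6,7-dimethoxy-2-(4-methoxyphenyl)-4H-chromen-4-one | COc1ccc(-c2oc3c(O)c(OC)c(OC)c(O)c3c(=O)c2OCc2ccccc2)cc1 | intermediate
12 | 3,8-bis(benzyloxy)-5-hydroxy-6,7-dimethoxy-2-(4-methoxyphenyl)-4H-chromen-4-one | COc1ccc(-c2oc3c(OCc4ccccc4)c(OC)c(OC)c(O)c3c(=O)c2OCc2ccccc2)cc1 | intermediate
13 | 3,8-bis(benzyloxy)-5,6,7-trimethoxy-2-(4-methoxyphenyl)-4H-chromen-4-one | COc1ccc(-c2oc3c(OCc4ccccc4)c(OC)c(OC)c(OC)c3c(=O)c2OCc2ccccc2)cc1 | intermediate
14 | 3,8-dihydroxy-5,6,7-trimethoxy-2-(4-methoxyphenyl)-4H-chromen-4-one | COc1ccc(-c2oc3c(O)c(OC)c(OC)c(OC)c3c(=O)c2O)cc1 | target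

**Step count and risks**

Total step count: 9. Longest linear sequence: 9 steps (steps 1 to 9, from 1 to 14).

Steps most likely to fail:

1. Step 6 (key ring closure). Ring closure may be outrun by redox exchange between the product hydroquinone and unreacted acylquinone, or by intermolecular addition and oligomerisation of the quinone. Fallback, setting out from ketone 5 and coming back at 11: ring C is closed on an aryl bromide and the hydroquinone is unmasked afterwards on the flavone.
   - Bromination of the single aryl C–H of 5 with NBS in MeCN should give 2-(benzyloxy)-1-(2-bromo-3,4,5,6-tetramethoxyphenyl)ethan-1-one F1.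
   - Aldol addition to 6 as in step 3 gives 2-(benzyloxy)-1-(2-bromo-3,4,5,6-tetramethoxyphenyl)-3-hydroxy-3-(4-methoxyphenyl)propan-1-one F2.
   - IBX oxidation gives 2-(benzyloxy)-1-(2-bromo-3,4,5,6-tetramethoxyphenyl)-3-(4-methoxyphenyl)propane-1,3-dione F3.
   - Intramolecular Ullmann-type O-arylation of the diketone enolate (CuI, 1,10-phenanthroline, K2CO3, DMF, 100 °C) closes ring C to 3-(benzyloxy)-5,6,7,8-tetramethoxy-2-(4-methoxyphenyl)-4H-chromen-4-one F4.
   - Oxidative demethylation of this robust flavone with (NH4)2Ce(NO3)6 in aqueous MeCN (or aqueous HNO3) gives 3-(benzyloxy)-6,7-dimethoxy-2-(4-methoxyphenyl)-4H-chromene-4,5,8-trione F5.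
   - Reduction with aqueous Na2S2O4 gives 11.

2. Step 5 (oxidative demethylation). The tetravalent cerium oxidant may attack the enolisable diketone, give ortho-quinone formation, or over-oxidise the ring instead of demethylating cleanly at the para positions. Fallback, setting out from arene 3 and coming back at 9: the hydroquinone oxygens are carried as acetals, so the diketone never meets cerium.
   - (NH4)2Ce(NO3)6 on 3 gives 2,3-dimethoxy-1,4-benzoquinone F6.
   - Na2S2O4 reduces it to 2,3-dimethoxybenzene-1,4-diol F7.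
   - MOMCl and iPr2NEt give 2,3-dimethoxy-1,4-bis(methoxymethoxy)benzene F8.
   - Ortho-lithiation (n-BuLi, THF, 0 °C) and acylation with amide 2 give 2-(benzyloxy)-1-[3,4-dimethoxy-2,5-bis(methoxymethoxy)phenyl]ethan-1-one F9.
   - Aldol addition to 6 gives 2-(benzyloxy)-1-[3,4-dimethoxy-2,5-bis(methoxymethoxy)phenyl]-3-hydroxy-3-(4-methoxyphenyl)propan-1-one F10.
   - IBX gives 2-(benzyloxy)-1-[3,4-dimethoxy-2,5-bis(methoxymethoxy)phenyl]-3-(4-methoxyphenyl)propane-1,3-dione F11.
   - HCl in MeOH at rt removes both acetals to give 2-(benzyloxy)-1-(2,5-dihydroxy-3,4-dimethoxyphenyl)-3-(4-methoxyphenyl)propane-1,3-dione F12.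
   - Ag2O with Na2SO4 in CH2Cl2 oxidises this hydroquinone to quinone 9.

3. Step 7 (selective 8-O-benzylation). Under basic alkylation the hydroquinone anion may be oxidised by air to the 5,8-quinone, and site selectivity may be lost by alkylation at both hydroxyls. Fallback, setting out from 11 and coming back at 14: the free hydroxyl is silylated without strong base.
   - TBSCl and imidazole in DMF should silylate only the non-chelated 8-hydroxyl, giving 3-(benzyloxy)-8-[(tert-butyldimethylsilyl)oxy]-5-hydroxy-6,7-dimethoxy-2-(4-methoxyphenyl)-4H-chromen-4-one F13.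
   - NaH and MeI in THF give 3-(benzyloxy)-8-[(tert-butyldimethylsilyl)oxy]-5,6,7-trimethoxy-2-(4-methoxyphenyl)-4H-chromen-4-one F14.
   - Bu4NF with AcOH in THF gives 3-(benzyloxy)-8-hydroxy-5,6,7-trimethoxy-2-(4-methoxyphenyl)-4H-chromen-4-one F15.
   - Hydrogenolysis (H2, 10% Pd/C) gives 14.

**Further compounds**

F1 | step 6 | 2-(benzyloxy)-1-(2-bromo-3,4,5,6-tetramethoxyphenyl)ethan-1-one | COc1c(Br)c(C(=O)COCc2ccccc2)c(OC)c(OC)c1OC
F2 | step 6 | 2-(benzyloxy)-1-(2-bromo-3,4,5,6-tetramethoxyphenyl)-3-hydroxy-3-(4-methoxyphenyl)propan-1-one | COc1ccc(C(O)C(OCc2ccccc2)C(=O)c2c(Br)c(OC)c(OC)c(OC)c2OC)cc1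
F3 | step 6 | 2-(benzyloxy)-1-(2-bromo-3,4,5,6-tetramethoxyphenyl)-3-(4-methoxyphenyl)propane-1,3-dione | COc1ccc(C(=O)C(OCc2ccccc2)C(=O)c2c(Br)c(OC)c(OC)c(OC)c2OC)cc1
F4 | step 6 | 3-(benzyloxy)-5,6,7,8-tetramethoxy-2-(4-methoxyphenyl)-4H-chromen-4-one | COc1ccc(-c2oc3c(OC)c(OC)c(OC)c(OC)c3c(=O)c2OCc2ccccc2)cc1
F5 | step 6 | 3-(benzyloxy)-6,7-dimethoxy-2-(4-methoxyphenyl)-4H-chromene-4,5,8-trione | COC1=C(OC)C(=O)C2=C(C1=O)C(=O)C(OCc1ccccc1)=C(c1ccc(OC)cc1)O2
F6 | step 5 | 2,3-dimethoxy-1,4-benzoquinone | COC1=C(OC)C(=O)C=CC1=O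
F7 | step 5 | 2,3-dimethoxybenzene-1,4-diol | COc1c(O)ccc(O)c1OC
F8 | step 5 | 2,3-dimethoxy-1,4-bis(methoxymethoxy)benzene | COCOc1ccc(OCOC)c(OC)c1OC
F9 | step 5 | 2-(benzyloxy)-1-[3,4-dimethoxy-2,5-bis(methoxymethoxy)phenyl]ethan-1-one | COCOc1cc(C(=O)COCc2ccccc2)c(OCOC)c(OC)c1OC
F10 | step 5 | 2-(benzyloxy)-1-[3,4-dimethoxy-2,5-bis(methoxymethoxy)phenyl]-3-hydroxy-3-(4-methoxyphenyl)propan-1-one | COCOc1cc(C(=O)C(OCc2ccccc2)C(O)c2ccc(OC)cc2)c(OCOC)c(OC)c1OC
F11 | step 5 | 2-(benzyloxy)-1-[3,4-dimethoxy-2,5-bis(methoxymethoxy)phenyl]-3-(4-methoxyphenyl)propane-1,3-dione | COCOc1cc(C(=O)C(OCc2ccccc2)C(=O)c2ccc(OC)cc2)c(OCOC)c(OC)c1OC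
F12 | step 5 | 2-(benzyloxy)-1-(2,5-dihydroxy-3,4-dimethoxyphenyl)-3-(4-methoxyphenyl)propane-1,3-dione | COc1ccc(C(=O)C(OCc2ccccc2)C(=O)c2cc(O)c(OC)c(OC)c2O)cc1
F13 | step 7 | 3-(benzyloxy)-8-[(tert-butyldimethylsilyl)oxy]-5-hydroxy-6,7-dimethoxy-2-(4-methoxyphenyl)-4H-chromen-4-one | COc1ccc(-c2oc3c(O[Si](C)(C)C(C)(C)C)c(OC)c(OC)c(O)c3c(=O)c2OCc2ccccc2)cc1
F14 | step 7 | 3-(benzyloxy)-8-[(tert-butyldimethylsilyl)oxy]-5,6,7-trimethoxy-2-(4-methoxyphenyl)-4H-chromen-4-one | COc1ccc(-c2oc3c(O[Si](C)(C)C(C)(C)C)c(OC)c(OC)c(OC)c3c(=O)c2OCc2ccccc2)cc1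
F15 | step 7 | 3-(benzyloxy)-8-hydroxy-5,6,7-trimethoxy-2-(4-methoxyphenyl)-4H-chromen-4-one | COc1ccc(-c2oc3c(O)c(OC)c(OC)c(OC)c3c(=O)c2OCc2ccccc2)cc1
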